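The central cyclohexene is cut by a retro-[4+2] disconnection. In this ring C1 bears the aroyl ketone, C2 the chalcone aryl ring, C3=C4 is the methyl-substituted alkene, C5 is CH2, and C6 bears the 2,4-dihydroxyphenyl ring. Because the ring alkene lies opposite the C1–C6 bond and C1 carries a carbonyl group, an endo Diels–Alder reaction of a free dienyl chalcone with a free chalcone dienophile, run by a Diels–Alderase, should form C1–C2 and C5–C6, close the ring and set all three stereocentres at once. Both partners arise from simple acetophenones by aldol condensations, one Suzuki coupling and one directed metalation–prenylation.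

Key step: step 12

Assumption: the structure is taken exactly as drawn, with a 3,5-dihydroxy-4-(3-methylbut-2-enyl)benzoyl group on C1 (no hydroxyl ortho to that ketone), so the dienophile is built with this substitution pattern and chelation-based activation of the enone is not available.

Step 1
Reactants: 1 2-methylbut-1-en-3-yne
Product: 2 4,4,5,5-tetramethyl-2-[(1E)-3-methylbuta-1,3-dien-1-yl]-1,3,2-dioxaborolane
Conditions: pinacolborane, Cp2Zr(H)Cl (5 mol%), Et3N (10 mol%), neat, sealed tube, 40 °C
Reagents that add atoms: pinacolborane, [H]B1OC(C)(C)C(C)(C)O1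
Why: Zirconium-catalysed syn-hydroboration of the terminal alkyne (hydrozirconation, then exchange to boron) should place boron on the terminal carbon and give the E-dienylboronate, the 1,1-disubstituted alkene staying untouched.

Step 2
Reactants: 3 1-(2,4-dihydroxyphenyl)ethan-1-one
Product: 4 1-(2,4-dihydroxy-3-iodophenyl)ethan-1-one
Conditions: I2 (0.4 equiv), HIO3 (0.2 equiv), EtOH/H2O, 40 °C
Reagents that add atoms: iodine, [I][I]; iodic acid, OI(=O)=O
Why: Electrophilic aromatic iodination of the resorcinol ring should go to the position between the two hydroxyl groups, as in the iodination of resorcinol itself, with all iodine ending up in the product.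

Step 3
Reactants: 4 1-(2,4-dihydroxy-3-iodophenyl)ethan-1-one; 5 4-hydroxybenzaldehyde
Product: 6 (2E)-1-(2,4-dihydroxy-3-iodophenyl)-3-(4-hydroxyphenyl)prop-2-en-1-one
Conditions: BF3·OEt2 (3 equiv), 1,4-dioxane, rt; aqueous MeOH work-up
Reagents that add atoms: none
Why: Acid-mediated Claisen–Schmidt condensation (the boron enolate of the ortho-hydroxy ketone adds to the activated aldehyde, then water is lost) tolerates the three free phenols and should give the thermodynamically favoured E-enone.

Step 4
Reactants: 6 (2E)-1-(2,4-dihydroxy-3-iodophenyl)-3-(4-hydroxyphenyl)prop-2-en-1-one; 2 4,4,5,5-tetramethyl-2-[(1E)-3-methylbuta-1,3-dien-1-yl]-1,3,2-dioxaborolane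
Product: 7 (2E)-1-{2,4-dihydroxy-3-[(1E)-3-methylbuta-1,3-dien-1-yl]phenyl}-3-(4-hydroxyphenyl)prop-2-en-1-one
Conditions: Pd(OAc)2 (5 mol%), SPhos (10 mol%), K3PO4 (3 equiv), degassed THF/H2O, 45 °C; work-up at pH 6–7, product kept cold under argon and used at once
Reagents that add atoms: none
Why: Suzuki–Miyaura coupling (oxidative addition of the aryl iodide to zerovalent palladium, transmetalation of the alkenylboronate with retention, reductive elimination) should deliver the E-diene without protecting groups, and the neutral work-up keeps the ortho-hydroxy diene from closing to a chromene.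

Step 5
Reactants: 8 1-(3,5-dihydroxyphenyl)ethan-1-one
Product: 9 1-[3,5-bis(methoxymethoxy)phenyl]ethan-1-one
Conditions: MOMCl (2.5 equiv), K2CO3, acetone, 50 °C
Reagents that add atoms: chloromethyl methyl ether, COCCl
Why: O-Alkylation of both phenoxides gives base-stable acetals that later serve as ortho-directing groups in step 7.

Step 6
Reactants: 9 1-[3,5-bis(methoxymethoxy)phenyl]ethan-1-one
Product: 10 rac-1-[3,5-bis(methoxymethoxy)phenyl]ethan-1-ol
Conditions: NaBH4, MeOH, 0 °C
Reagents that add atoms: none
Why: Hydride reduction masks the ketone as an alcohol whose alkoxide tolerates n-butyllithium; the new stereocentre is racemic and is erased again in step 8.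

Step 7
Reactants: 10 rac-1-[3,5-bis(methoxymethoxy)phenyl]ethan-1-ol; 11 1-bromo-3-methylbut-2-ene
Product: 13 rac-1-[3,5-bis(methoxymethoxy)-4-(3-methylbut-2-en-1-yl)phenyl]ethan-1-ol, via dilithiated alkoxide 12 (not isolated)
Conditions: n-BuLi (2.3 equiv), TMEDA, THF, 0 °C; then CuBr·SMe2 (10 mol%), 11, −40 °C to rt; work-up with water
Reagents that add atoms: none
Why: Directed ortho-metalation: after deprotonation of the alcohol, the second equivalent of base should lithiate the ring position flanked by both methoxymethoxy groups, and copper-catalysed SN2 allylation of the aryllithium gives the linear prenyl arene.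

Step 8
Reactants: 13 rac-1-[3,5-bis(methoxymethoxy)-4-(3-methylbut-2-en-1-yl)phenyl]ethan-1-ol
Product: 14 1-[3,5-bis(methoxymethoxy)-4-(3-methylbut-2-en-1-yl)phenyl]ethan-1-one
Conditions: MnO2 (activated, 15 equiv), CH2Cl2, rt
Reagents that add atoms: none
Why: Activated manganese dioxide oxidises the benzylic alcohol back to the aryl ketone without touching the prenyl alkene or the acetals.

Step 9
Reactants: 15 2,4-dihydroxybenzaldehyde
Product: 16 2,4-bis(methoxymethoxy)benzaldehyde
Conditions: NaH (2.4 equiv), MOMCl (2.4 equiv), DMF, 0 °C to rt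
Reagents that add atoms: chloromethyl methyl ether, COCCl
Why: Williamson-type acetalisation of both phenols, the chelated ortho-hydroxyl included, removes the phenoxide charge that would deactivate the aldehyde in step 10.

Step 10
Reactants: 14 1-[3,5-bis(methoxymethoxy)-4-(3-methylbut-2-en-1-yl)phenyl]ethan-1-one; 16 2,4-bis(methoxymethoxy)benzaldehyde
Product: 17 (2E)-1-[3,5-bis(methoxymethoxy)-4-(3-methylbut-2-en-1-yl)phenyl]-3-[2,4-bis(methoxymethoxy)phenyl]prop-2-en-1-one
Conditions: KOH (3 equiv), EtOH/H2O, rt
Reagents that add atoms: none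
Why: Claisen–Schmidt condensation: only 14 can enolise and only 16 is an aldehyde, and E1cB loss of water from the aldol gives the E-enone.

Step 11
Reactants: 17 (2E)-1-[3,5-bis(methoxymethoxy)-4-(3-methylbut-2-en-1-yl)phenyl]-3-[2,4-bis(methoxymethoxy)phenyl]prop-2-en-1-one
Product: 18 (2E)-1-[3,5-dihydroxy-4-(3-methylbut-2-en-1-yl)phenyl]-3-(2,4-dihydroxyphenyl)prop-2-en-1-one
Conditions: 3 M HCl, MeOH, 40 °C, in the dark, short reaction time
Reagents that add atoms: none
Why: Acid-catalysed methanolysis of the four aryl methoxymethyl acetals, kept mild, short and dark so that the prenyl group does not cyclise onto a flanking phenol and the 2-hydroxychalcone does not isomerise and close to a flavylium ion.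

Step 12
Reactants: 7 (2E)-1-{2,4-dihydroxy-3-[(1E)-3-methylbuta-1,3-dien-1-yl]phenyl}-3-(4-hydroxyphenyl)prop-2-en-1-one; 18 (2E)-1-[3,5-dihydroxy-4-(3-methylbut-2-en-1-yl)phenyl]-3-(2,4-dihydroxyphenyl)prop-2-en-1-one
Product: 19 (2E)-1-{3-[(1S,5S,6R)-6-[3,5-dihydroxy-4-(3-methylbut-2-en-1-yl)benzoyl]-5-(2,4-dihydroxyphenyl)-3-methylcyclohex-2-en-1-yl]-2,4-dihydroxyphenyl}-3-(4-hydroxyphenyl)prop-2-en-1-one
Conditions: recombinant Morus alba Diels–Alderase MaDA (endo-selective, FAD-dependent, catalytic), 18 (2 equiv), 7 added in portions, Tris-HCl buffer pH 8.0, 10% v/v DMSO, 37 °C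
Reagents that add atoms: none
Why: The Diels–Alderase should hold the s-cis diene of 7 over the enone of 18 and let a concerted, asynchronous [4+2] cycloaddition join the enone α-carbon to the aryl-bearing diene terminus (C1–C2) and the enone β-carbon to the CH2 terminus (C5–C6), without cofactor turnover. The closest known reaction is the MaDA-catalysed union of morachalcone A with dehydroprenyl phenols to the natural endo adducts of this family, the same pair of bonds in the same substrate class (chalcone enone plus 1-aryl-3-methylbutadiene). The cyclohexene closes by intermolecular cycloaddition, suprafacial on both components, and the 1-aryl and 3-methyl groups of the diene both direct the aroyl-bearing carbon next to the aryl-bearing one. The trans relation C1/C6 follows from the E-enone, the cis relation C1/C2 from the endo placement of the aroyl group under the diene, and the absolute sense (C1 R, C2 S, C6 S by the labels above, the configuration of the natural endo adducts) from the enone face that the active site exposes. The step needs endo over exo, one enantioface, and cross- over self-cycloaddition of 7, whose own enone is a potential dienophile; an excess of 18 and portionwise addition of 7 should secure the last. The enone of 18 lacks the hydroxyl ortho to the carbonyl that the natural dienophile carries, so binding rests on the unchanged 2,4-dihydroxyphenyl ring, the enone and the hydroxy–prenyl–hydroxy triad, and a small panel of MaDA homologues is screened first.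

Compound list
1 | 2-methylbut-1-en-3-yne | C=C(C)C#C | starting material
2 | 4,4,5,5-tetramethyl-2-[(1E)-3-methylbuta-1,3-dien-1-yl]-1,3,2-dioxaborolane | C=C(C)/C=C/B1OC(C)(C)C(C)(C)O1 | intermediate
3 | 1-(2,4-dihydroxyphenyl)ethan-1-one | CC(=O)c1ccc(O)cc1O | starting material
4 | 1-(2,4-dihydroxy-3-iodophenyl)ethan-1-one | CC(=O)c1ccc(O)c(I)c1O | intermediate
5 | 4-hydroxybenzaldehyde | O=Cc1ccc(O)cc1 | starting material
6 | (2E)-1-(2,4-dihydroxy-3-iodophenyl)-3-(4-hydroxyphenyl)prop-2-en-1-one | O=C(/C=C/c1ccc(O)cc1)c1ccc(O)c(I)c1O | intermediate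
7 | (2E)-1-{2,4-dihydroxy-3-[(1E)-3-methylbuta-1,3-dien-1-yl]phenyl}-3-(4-hydroxyphenyl)prop-2-en-1-one (free diene) | C=C(C)/C=C/c1c(O)ccc(C(=O)/C=C/c2ccc(O)cc2)c1O | intermediate
8 | 1-(3,5-dihydroxyphenyl)ethan-1-one | CC(=O)c1cc(O)cc(O)c1 | starting material
9 | 1-[3,5-bis(methoxymethoxy)phenyl]ethan-1-one | CC(=O)c1cc(OCOC)cc(OCOC)c1 | intermediate
10 | rac-1-[3,5-bis(methoxymethoxy)phenyl]ethan-1-ol | CC(O)c1cc(OCOC)cc(OCOC)c1 | intermediate
11 | 1-bromo-3-methylbut-2-ene (prenyl bromide) | CC(C)=CCBr | starting material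
12 | lithium 1-[4-lithio-3,5-bis(methoxymethoxy)phenyl]ethan-1-olate (dilithiated alkoxide, racemic) | [Li]OC(C)c1cc(OCOC)c([Li])c(OCOC)c1 | intermediate
13 | rac-1-[3,5-bis(methoxymethoxy)-4-(3-methylbut-2-en-1-yl)phenyl]ethan-1-ol | CC(O)c1cc(OCOC)c(CC=C(C)C)c(OCOC)c1 | intermediate
14 | 1-[3,5-bis(methoxymethoxy)-4-(3-methylbut-2-en-1-yl)phenyl]ethan-1-one | CC(=O)c1cc(OCOC)c(CC=C(C)C)c(OCOC)c1 | intermediate
15 | 2,4-dihydroxybenzaldehyde | O=Cc1ccc(O)cc1O | starting material
16 | 2,4-bis(methoxymethoxy)benzaldehyde | O=Cc1ccc(OCOC)cc1OCOC | intermediate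
17 | (2E)-1-[3,5-bis(methoxymethoxy)-4-(3-methylbut-2-en-1-yl)phenyl]-3-[2,4-bis(methoxymethoxy)phenyl]prop-2-en-1-one | CC(C)=CCc1c(OCOC)cc(C(=O)/C=C/c2ccc(OCOC)cc2OCOC)cc1OCOC | intermediate
18 | (2E)-1-[3,5-dihydroxy-4-(3-methylbut-2-en-1-yl)phenyl]-3-(2,4-dihydroxyphenyl)prop-2-en-1-one (free dienophile) | CC(C)=CCc1c(O)cc(C(=O)/C=C/c2ccc(O)cc2O)cc1O | intermediate
19 | (2E)-1-{3-[(1S,5S,6R)-6-[3,5-dihydroxy-4-(3-methylbut-2-en-1-yl)benzoyl]-5-(2,4-dihydroxyphenyl)-3-methylcyclohex-2-en-1-yl]-2,4-dihydroxyphenyl}-3-(4-hydroxyphenyl)prop-2-en-1-one; aroyl and chalcone aryl cis, aroyl and 2,4-dihydroxyphenyl trans | CC(C)=CCc1c(O)cc(C(=O)[C@H]2[C@@H](c3c(O)ccc(C(=O)/C=C/c4ccc(O)cc4)c3O)C=C(C)C[C@@H]2c2ccc(O)cc2O)cc1O | target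

Total step count: 12. Longest linear sequence: 7 steps (steps 5, 6, 7, 8, 10, 11, 12, from 8 to 19).

Steps most likely to fail

Step 12. The enzyme may bind the isomeric dienophile poorly or turn it over slowly, because its enone lacks the internal hydrogen bond of the natural substrate. The diene may also be consumed by cycloaddition to its own enone or by cyclisation in the buffer. The fallback sets out from 7 and 17 and comes back at 19. It uses the uncatalysed cycloaddition of fully protected partners followed by resolution. 7 is capped with MOMCl and NaH in DMF to (2E)-1-{2,4-bis(methoxymethoxy)-3-[(1E)-3-methylbuta-1,3-dien-1-yl]phenyl}-3-[4-(methoxymethoxy)phenyl]prop-2-en-1-one F1. F1 and an excess of 17 are then forced to react (toluene, 2,6-di-tert-butyl-4-methylphenol, 170 °C, sealed tube, or 15 kbar in CH2Cl2); a chalcone without an ortho-hydroxyl is a sluggish dienophile, hence the forcing conditions. The racemic endo adduct is separated from the exo isomer on silica and resolved by preparative HPLC on a chiral stationary phase to give the (1S,5S,6R)-heptakis(methoxymethyl) ether of 19 F2. 3 M HCl in MeOH at 40 °C should then cleave the seven acetals and return to the route at 19.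

Step 4. Oxidative addition may stall on the electron-rich bis-phenoxide iodide, the alkenylboronate may protodeboronate, or the free ortho-hydroxy diene may be lost by ring closure to a chromene during coupling or work-up. The fallback sets out from 6 and comes back at 7. 6 is acetylated (Ac2O, pyridine, 4-(dimethylamino)pyridine) to (2E)-1-(2,4-diacetoxy-3-iodophenyl)-3-(4-acetoxyphenyl)prop-2-en-1-one F3. Coupling with 2 under anhydrous conditions (Pd(PPh3)4, K3PO4, 1,4-dioxane, 80 °C) should give (2E)-1-{2,4-diacetoxy-3-[(1E)-3-methylbuta-1,3-dien-1-yl]phenyl}-3-(4-acetoxyphenyl)prop-2-en-1-one F4, a stable, storable form of the diene. K2CO3 in MeOH at 0 °C then removes the three acetates just before use and returns to the route at 7.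

Step 3. The acid-promoted condensation may stop at a boron chelate of the ortho-hydroxy ketone, or the 2'-hydroxychalcone formed may close to the flavanone. The fallback sets out from 4 and comes back at 6. It uses a base-mediated condensation of protected partners. 4 is converted with MOMCl and NaH in DMF into 1-[3-iodo-2,4-bis(methoxymethoxy)phenyl]ethan-1-one F5. Claisen–Schmidt condensation with commercial 4-(methoxymethoxy)benzaldehyde (KOH, EtOH/H2O, rt) should give (2E)-1-[3-iodo-2,4-bis(methoxymethoxy)phenyl]-3-[4-(methoxymethoxy)phenyl]prop-2-en-1-one F6. 3 M HCl in MeOH (no diene is present yet) cleaves the acetals and returns to the route at 6.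

Further compounds
F1 | step 12 | (2E)-1-{2,4-bis(methoxymethoxy)-3-[(1E)-3-methylbuta-1,3-dien-1-yl]phenyl}-3-[4-(methoxymethoxy)phenyl]prop-2-en-1-one | C=C(C)/C=C/c1c(OCOC)ccc(C(=O)/C=C/c2ccc(OCOC)cc2)c1OCOC
F2 | step 12 | (1S,5S,6R)-heptakis(methoxymethyl) ether of 19 | CC(C)=CCc1c(OCOC)cc(C(=O)[C@H]2[C@@H](c3c(OCOC)ccc(C(=O)/C=C/c4ccc(OCOC)cc4)c3OCOC)C=C(C)C[C@@H]2c2ccc(OCOC)cc2OCOC)cc1OCOC
F3 | step 4 | (2E)-1-(2,4-diacetoxy-3-iodophenyl)-3-(4-acetoxyphenyl)prop-2-en-1-one | O=C(/C=C/c1ccc(OC(C)=O)cc1)c1ccc(OC(C)=O)c(I)c1OC(C)=O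
F4 | step 4 | (2E)-1-{2,4-diacetoxy-3-[(1E)-3-methylbuta-1,3-dien-1-yl]phenyl}-3-(4-acetoxyphenyl)prop-2-en-1-one | C=C(C)/C=C/c1c(OC(C)=O)ccc(C(=O)/C=C/c2ccc(OC(C)=O)cc2)c1OC(C)=O
F5 | step 3 | 1-[3-iodo-2,4-bis(methoxymethoxy)phenyl]ethan-1-one | CC(=O)c1ccc(OCOC)c(I)c1OCOC
F6 | step 3 | (2E)-1-[3-iodo-2,4-bis(methoxymethoxy)phenyl]-3-[4-(methoxymethoxy)phenyl]prop-2-en-1-one | O=C(/C=C/c1ccc(OCOC)cc1)c1ccc(OCOC)c(I)c1OCOC
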